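## Retrosynthetic overview
1. The last step is one acid treatment. It frees both CO2H groups (held as tert-butyl esters) and the phenol (held as a MOM ether).
2. Trienone: cut the C=C next to the aryl ketone. This is an aldol condensation of an aryl methyl ketone with tert-butyl (2E,4E)-6-oxohexa-2,4-dienoate, made in one pot from fumaraldehyde mono-acetal and a stabilised ylide.
3. Side-chain enoate: cut C2=C3 (Wittig), then remove the formyl carbon (linear hydroformylation). This leads back to an (R)-3-arylbut-1-ene.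
4. Benzylic stereocentre: Ni-catalysed asymmetric hydrovinylation of a styrene. The styrene comes from 2'-hydroxy-5'-methoxyacetophenone by ortho-bromination, MOM protection and Suzuki vinylation.
5. Rings: none is formed. The single benzene ring is bought with the starting acetophenone.

Assumption: the (Sa,Rc,Rc) antipode of the BINOL/bis(1-phenylethyl)amine phosphoramidite gives the R alkene, since its mirror image gives (S)-3-phenylbut-1-ene; both antipodes are sold, so the other one is used if the sense is reversed on this substrate.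

## Route

Step 1
Reactants: 1 1-(2-hydroxy-5-methoxyphenyl)ethan-1-one
Product: 2 1-(3-bromo-2-hydroxy-5-methoxyphenyl)ethan-1-one
Conditions: NBS (1.0 equiv), i-Pr2NH (10 mol %), CH2Cl2, 0 °C to rt
Reagents that add atoms: N-bromosuccinimide, O=C1CCC(=O)N1Br
Why: Electrophilic aromatic bromination goes to the only free position ortho to the phenol OH (para is blocked by OMe), and the amine-catalysed NBS protocol avoids bromination of the acetyl group.

Step 2
Reactants: 2 1-(3-bromo-2-hydroxy-5-methoxyphenyl)ethan-1-one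
Product: 3 1-[3-bromo-5-methoxy-2-(methoxymethoxy)phenyl]ethan-1-one
Conditions: MOMCl (1.5 equiv), K2CO3 (2 equiv), acetone, reflux
Reagents that add atoms: chloromethyl methyl ether, COCCl
Why: Williamson-type O-alkylation of the chelated phenol masks the acidic OH for the cationic nickel catalyst and the enolate step, and the MOM group falls off later together with the esters.

Step 3
Reactants: 3 1-[3-bromo-5-methoxy-2-(methoxymethoxy)phenyl]ethan-1-one
Product: 4 1-[3-ethenyl-5-methoxy-2-(methoxymethoxy)phenyl]ethan-1-one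
Conditions: vinyl-Bpin (1.3 equiv), Pd(dppf)Cl2 (3 mol %), K2CO3 (2 equiv), dioxane/H2O 4:1, 85 °C
Reagents that add atoms: 4,4,5,5-tetramethyl-2-vinyl-1,3,2-dioxaborolane, C=CB1OC(C)(C)C(C)(C)O1
Why: Suzuki–Miyaura coupling replaces the aryl bromide by vinyl and tolerates the ketone and the MOM acetal.

Step 4
Reactants: 4 1-[3-ethenyl-5-methoxy-2-(methoxymethoxy)phenyl]ethan-1-one
Product: 5 1-{3-[(2R)-but-3-en-2-yl]-5-methoxy-2-(methoxymethoxy)phenyl}ethan-1-one
Conditions: ethylene (1 atm), [(allyl)NiBr]2 (1 mol %), (Sa,Rc,Rc)-BINOL bis(1-phenylethyl)amine phosphoramidite (2 mol %), NaBArF (2 mol %), CH2Cl2, −70 °C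
Reagents that add atoms: ethylene, C=C
Why: In the Ni-catalysed asymmetric hydrovinylation the cationic Ni–H adds to the styrene to give an η3-benzyl nickel species, which inserts ethylene and β-H-eliminates to give only the branched 3-arylbut-1-ene, while the chiral phosphoramidite selects the styrene face so that the new benzylic centre is R.

Step 5
Reactants: 5 1-{3-[(2R)-but-3-en-2-yl]-5-methoxy-2-(methoxymethoxy)phenyl}ethan-1-one
Product: 7 tert-butyl (2E,6R)-6-[3-acetyl-5-methoxy-2-(methoxymethoxy)phenyl]hept-2-enoate, via aldehyde 6 (not isolated)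
Conditions: Rh(acac)(CO)2 (1 mol %), Xantphos (3 mol %), CO/H2 1:1 (10 bar), toluene, 70 °C; vent; Ph3P=CHCO2t-Bu (1.2 equiv), rt
Reagents that add atoms: carbon monoxide, [C-]#[O+]; tert-butyl (triphenyl-λ5-phosphanylidene)acetate, CC(C)(C)OC(=O)C=P(c1ccccc1)(c1ccccc1)c1ccccc1
Why: Linear-selective Rh/Xantphos hydroformylation (wide bite angle and the allylic branch both disfavour the branched Rh-alkyl, so the stereocentre is untouched) is followed in the same pot by an E-selective Wittig olefination that attacks the aldehyde only and leaves the aryl ketone alone.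

Step 6
Reactants: 8 (2E)-4,4-dimethoxybut-2-enal
Product: 10 tert-butyl (2E,4E)-6-oxohexa-2,4-dienoate, via dienoate acetal 9 (not isolated)
Conditions: Ph3P=CHCO2t-Bu (1.05 equiv), CH2Cl2, 0 °C to rt; concentrate; p-TsOH·H2O (5 mol %), acetone/H2O 10:1, rt
Reagents that add atoms: tert-butyl (triphenyl-λ5-phosphanylidene)acetate, CC(C)(C)OC(=O)C=P(c1ccccc1)(c1ccccc1)c1ccccc1; water, O
Why: An E-selective Wittig olefination of the enal is followed by acid-catalysed hydrolysis of the dienyl dimethyl acetal, which is much faster than loss of the tert-butyl ester.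

Step 7
Reactants: 7 tert-butyl (2E,6R)-6-[3-acetyl-5-methoxy-2-(methoxymethoxy)phenyl]hept-2-enoate; 10 tert-butyl (2E,4E)-6-oxohexa-2,4-dienoate
Product: 14 tert-butyl (2E,4E,6E)-8-{3-[(2R,5E)-7-tert-butoxy-7-oxohept-5-en-2-yl]-5-methoxy-2-(methoxymethoxy)phenyl}-8-oxoocta-2,4,6-trienoate, via lithium enolate 11 (not isolated), via lithium aldolate 12 (not isolated), via mesylate 13 (not isolated)
Conditions: LiHMDS (1.05 equiv), THF, −78 °C; 10 (1.2 equiv), −78 °C; MsCl (1.5 equiv), −78 to 0 °C; Et3N (4 equiv), 0 °C to rt, dark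
Reagents that add atoms: none
Why: This aldol condensation is run as a kinetic 1,2-aldol addition of the methyl ketone enolate to the non-enolisable aldehyde, then mesylation and E1cB elimination to the fully conjugated E enone, with the remote R centre not involved.

Step 8
Reactants: 14 tert-butyl (2E,4E,6E)-8-{3-[(2R,5E)-7-tert-butoxy-7-oxohept-5-en-2-yl]-5-methoxy-2-(methoxymethoxy)phenyl}-8-oxoocta-2,4,6-trienoate
Product: 15 (2E,4E,6E)-8-{3-[(2R,5E)-6-carboxyhex-5-en-2-yl]-2-hydroxy-5-methoxyphenyl}-8-oxoocta-2,4,6-trienoic acid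
Conditions: TFA/CH2Cl2 1:3, H2O (5 equiv), 0 °C to rt, dark
Reagents that add atoms: none
Why: Acidolysis with TFA cleaves both tert-butyl esters by the E1 path and hydrolyses the MOM acetal (made labile by the ortho carbonyl) in one operation, with no base or nucleophile touching the trienone or the stereocentre.

## Compound list
1 | 1-(2-hydroxy-5-methoxyphenyl)ethan-1-one | COc1cc(C(C)=O)c(O)cc1 | starting material
2 | 1-(3-bromo-2-hydroxy-5-methoxyphenyl)ethan-1-one | COc1cc(C(C)=O)c(O)c(Br)c1 | intermediate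
3 | 1-[3-bromo-5-methoxy-2-(methoxymethoxy)phenyl]ethan-1-one | COc1cc(C(C)=O)c(OCOC)c(Br)c1 | intermediate
4 | 1-[3-ethenyl-5-methoxy-2-(methoxymethoxy)phenyl]ethan-1-one | COc1cc(C(C)=O)c(OCOC)c(C=C)c1 | intermediate
5 | 1-{3-[(2R)-but-3-en-2-yl]-5-methoxy-2-(methoxymethoxy)phenyl}ethan-1-one | COc1cc(C(C)=O)c(OCOC)c([C@H](C)C=C)c1 | intermediate
6 | (4R)-4-[3-acetyl-5-methoxy-2-(methoxymethoxy)phenyl]pentanal | COc1cc(C(C)=O)c(OCOC)c([C@H](C)CCC=O)c1 | intermediate
7 | tert-butyl (2E,6R)-6-[3-acetyl-5-methoxy-2-(methoxymethoxy)phenyl]hept-2-enoate | COc1cc(C(C)=O)c(OCOC)c([C@H](C)CC/C=C/C(=O)OC(C)(C)C)c1 | intermediate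
8 | (2E)-4,4-dimethoxybut-2-enal (fumaraldehyde mono(dimethyl acetal)) | COC(OC)/C=C/C=O | starting material
9 | tert-butyl (2E,4E)-6,6-dimethoxyhexa-2,4-dienoate | COC(OC)/C=C/C=C/C(=O)OC(C)(C)C | intermediate
10 | tert-butyl (2E,4E)-6-oxohexa-2,4-dienoate | O=C/C=C/C=C/C(=O)OC(C)(C)C | intermediate
11 | lithium 1-{3-[(2R,5E)-7-tert-butoxy-7-oxohept-5-en-2-yl]-5-methoxy-2-(methoxymethoxy)phenyl}ethen-1-olate | COc1cc(C(=C)[O-])c(OCOC)c([C@H](C)CC/C=C/C(=O)OC(C)(C)C)c1.[Li+] | intermediate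
12 | lithium alkoxide of tert-butyl (2E,4E)-8-{3-[(2R,5E)-7-tert-butoxy-7-oxohept-5-en-2-yl]-5-methoxy-2-(methoxymethoxy)phenyl}-6-hydroxy-8-oxoocta-2,4-dienoate (both C6 epimers) | COc1cc(C(=O)CC([O-])/C=C/C=C/C(=O)OC(C)(C)C)c(OCOC)c([C@H](C)CC/C=C/C(=O)OC(C)(C)C)c1.[Li+] | intermediate
13 | tert-butyl (2E,4E)-8-{3-[(2R,5E)-7-tert-butoxy-7-oxohept-5-en-2-yl]-5-methoxy-2-(methoxymethoxy)phenyl}-6-(methanesulfonyloxy)-8-oxoocta-2,4-dienoate (both C6 epimers) | COc1cc(C(=O)CC(OS(C)(=O)=O)/C=C/C=C/C(=O)OC(C)(C)C)c(OCOC)c([C@H](C)CC/C=C/C(=O)OC(C)(C)C)c1 | intermediate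
14 | tert-butyl (2E,4E,6E)-8-{3-[(2R,5E)-7-tert-butoxy-7-oxohept-5-en-2-yl]-5-methoxy-2-(methoxymethoxy)phenyl}-8-oxoocta-2,4,6-trienoate | COc1cc(C(=O)/C=C/C=C/C=C/C(=O)OC(C)(C)C)c(OCOC)c([C@H](C)CC/C=C/C(=O)OC(C)(C)C)c1 | intermediate
15 | (2E,4E,6E)-8-{3-[(2R,5E)-6-carboxyhex-5-en-2-yl]-2-hydroxy-5-methoxyphenyl}-8-oxoocta-2,4,6-trienoic acid (CNP0274934.1) | COc1cc(C(=O)/C=C/C=C/C=C/C(=O)O)c(O)c([C@H](C)CC/C=C/C(=O)O)c1 | target

## Step count and risks
Total step count: 8.
Longest linear sequence: 7 (steps 1, 2, 3, 4, 5, 7, 8). Step 6 is a one-step branch.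

**Step 4 (asymmetric hydrovinylation).** The ketone and MOM oxygens may slow the cationic Ni–H catalyst, and the ee on this ortho-substituted styrene is unproven.

The fallback uses chirality transfer in place of catalysis. It sets out from 1 and comes back to the route at 5, replacing steps 1–4.
- Mitsunobu etherification of 1 with enantiopure (R,E)-pent-3-en-2-ol (PPh3, DIAD, toluene, 0 °C, SN2 inversion) gives 1-{5-methoxy-2-[(2S,3E)-pent-3-en-2-yloxy]phenyl}ethan-1-one F1.
- Heating in N,N-diethylaniline at 180 °C triggers an aromatic Claisen rearrangement to the only free ortho position. It passes through 2-acetyl-4-methoxy-6-[(2R,3E)-pent-3-en-2-yl]cyclohexa-2,4-dien-1-one F2.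
- F2 enolises to 1-{2-hydroxy-5-methoxy-3-[(2R,3E)-pent-3-en-2-yl]phenyl}ethan-1-one F3. The shift is suprafacial with the carbinol methyl outside in the transition state, so the S ether gives the R,E product. The minor Z isomer has the opposite configuration and is removed by chromatography.
- Ethenolysis (Hoveyda–Grubbs II, ethylene 5 bar, CH2Cl2) trims the propenyl end to 1-{3-[(2R)-but-3-en-2-yl]-2-hydroxy-5-methoxyphenyl}ethan-1-one F4.
- MOMCl/K2CO3 as in step 2 then gives 5.

**Step 7 (aldol condensation with 10).** Aldehyde 10 is activated for Michael addition from both ends, so the enolate may add 1,4 or 1,6, and the product may oligomerise.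

The fallback grows the chain stepwise and makes the last C=C by Wittig olefination. It sets out from 7 (with purchased 8) and comes back at 14.
- Claisen–Schmidt condensation of 7 with the ester-free aldehyde 8 (Ba(OH)2·8H2O, MeOH, rt) runs through tert-butyl (2E,6R)-6-{3-[(4E)-3-hydroxy-6,6-dimethoxyhex-4-enoyl]-5-methoxy-2-(methoxymethoxy)phenyl}hept-2-enoate F5.
- F5 loses water to give tert-butyl (2E,6R)-6-{3-[(2E,4E)-6,6-dimethoxyhexa-2,4-dienoyl]-5-methoxy-2-(methoxymethoxy)phenyl}hept-2-enoate F6.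
- Brief PPTS in acetone/H2O unmasks tert-butyl (2E,6R)-6-{5-methoxy-2-(methoxymethoxy)-3-[(2E,4E)-6-oxohexa-2,4-dienoyl]phenyl}hept-2-enoate F7.
- Ph3P=CHCO2t-Bu (CH2Cl2, rt) olefinates the aldehyde of F7 selectively to give 14.

**Step 8 (global acidolysis).** The free 2'-hydroxy trienone may close to a chromanone by oxa-Michael addition, or the polyene may isomerise in acid.

The fallback deprotects before the polyene exists and forms the trienone last under base. It sets out from 7 and 10 and comes back at 15.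
- TFA/CH2Cl2/H2O converts 7 into (2E,6R)-6-(3-acetyl-2-hydroxy-5-methoxyphenyl)hept-2-enoic acid F8.
- The same conditions convert 10 into (2E,4E)-6-oxohexa-2,4-dienoic acid F9.
- Claisen–Schmidt condensation of the two unprotected partners (KOH, EtOH/H2O, 0 °C to rt) runs through (2E,4E)-8-{3-[(2R,5E)-6-carboxyhex-5-en-2-yl]-2-hydroxy-5-methoxyphenyl}-6-hydroxy-8-oxoocta-2,4-dienoic acid F10.
- Cold acidification then gives 15.
- In base the product is held as the open phenoxide, and the carboxylates reduce the Michael reactivity of both chains.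

## Further compounds
F1 | step 4 | 1-{5-methoxy-2-[(2S,3E)-pent-3-en-2-yloxy]phenyl}ethan-1-one | COc1cc(C(C)=O)c(O[C@@H](C)/C=C/C)cc1
F2 | step 4 | 2-acetyl-4-methoxy-6-[(2R,3E)-pent-3-en-2-yl]cyclohexa-2,4-dien-1-one | COC1=CC([C@H](C)/C=C/C)C(=O)C(C(C)=O)=C1
F3 | step 4 | 1-{2-hydroxy-5-methoxy-3-[(2R,3E)-pent-3-en-2-yl]phenyl}ethan-1-one | COc1cc(C(C)=O)c(O)c([C@H](C)/C=C/C)c1
F4 | step 4 | 1-{3-[(2R)-but-3-en-2-yl]-2-hydroxy-5-methoxyphenyl}ethan-1-one | COc1cc(C(C)=O)c(O)c([C@H](C)C=C)c1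
F5 | step 7 | tert-butyl (2E,6R)-6-{3-[(4E)-3-hydroxy-6,6-dimethoxyhex-4-enoyl]-5-methoxy-2-(methoxymethoxy)phenyl}hept-2-enoate | COc1cc(C(=O)CC(O)/C=C/C(OC)OC)c(OCOC)c([C@H](C)CC/C=C/C(=O)OC(C)(C)C)c1
F6 | step 7 | tert-butyl (2E,6R)-6-{3-[(2E,4E)-6,6-dimethoxyhexa-2,4-dienoyl]-5-methoxy-2-(methoxymethoxy)phenyl}hept-2-enoate | COc1cc(C(=O)/C=C/C=C/C(OC)OC)c(OCOC)c([C@H](C)CC/C=C/C(=O)OC(C)(C)C)c1
F7 | step 7 | tert-butyl (2E,6R)-6-{5-methoxy-2-(methoxymethoxy)-3-[(2E,4E)-6-oxohexa-2,4-dienoyl]phenyl}hept-2-enoate | COc1cc(C(=O)/C=C/C=C/C=O)c(OCOC)c([C@H](C)CC/C=C/C(=O)OC(C)(C)C)c1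
F8 | step 8 | (2E,6R)-6-(3-acetyl-2-hydroxy-5-methoxyphenyl)hept-2-enoic acid | COc1cc(C(C)=O)c(O)c([C@H](C)CC/C=C/C(=O)O)c1
F9 | step 8 | (2E,4E)-6-oxohexa-2,4-dienoic acid | O=C/C=C/C=C/C(=O)O
F10 | step 8 | (2E,4E)-8-{3-[(2R,5E)-6-carboxyhex-5-en-2-yl]-2-hydroxy-5-methoxyphenyl}-6-hydroxy-8-oxoocta-2,4-dienoic acid | COc1cc(C(=O)CC(O)/C=C/C=C/C(=O)O)c(O)c([C@H](C)CC/C=C/C(=O)O)c1
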